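| flask | Sub | Rea | remark | time |
|---|---|---|---|---|
| epsilon | 0.40 M | 0.22 M | run made earlier |  |
| gamma | 0.40 M | 0.88 M | run made earlier |  |
| zeta | 0.80 M | 0.44 M | run made earlier |  |
| flask | 0.40 M | 0.440 M |  | 2.0 h |

| run | time / min | Sub / % | Sub.Rea / % | Int2 / % |
|---|---|---|---|---|
| epsilon | 8.00 | 51 | 17 | 3 |
| epsilon | 25.0 | 35 | 25 | 5 |
| epsilon | 40.0 | 35 | 29 | 8 |
| epsilon | 60.0 | 30 | 31 | 7 |
| epsilon | 90.0 | 33 | 36 | 8 |
| epsilon | 120 | 32 | 37 | 8 |
| gamma | 20.0 | 8 | 51 | 24 |
| gamma | 40.0 | 8 | 47 | 38 |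
| gamma | 60.0 | 1 | 40 | 48 |
| gamma | 80.0 | 1 | 32 | 58 |
| gamma | 90.0 | 0 | 32 | 59 |
| gamma | 120 | 2 | 21 | 71 |
| zeta | 10.0 | 37 | 28 | 0 |
| zeta | 20.0 | 31 | 32 | 3 |
| zeta | 30.0 | 34 | 39 | 5 |
| zeta | 60.0 | 31 | 41 | 5 |
| zeta | 120 | 30 | 44 | 7 |

(each reading ± 1.5 percentage points)

- what is said of Sub.Rea includes Tsp
- Tsp is a solid; its amount is given per volume of the solution
- steps thought possible: Sub + Rea -> Sub.Rea; Rea + Sub.Rea -> Int2; Rea + Int2 -> Rea.Int2; Tsp <-> Sub.Rea; Sub <-> Int

* amount of Sub at 2.0 h, in percent of the Sub charged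
* amount of Sub.Rea at 2.0 h, in percent of the Sub charged
* amount of Int2 at 2.0 h, in percent of the Sub charged
* amount of Rea.Int2 at 2.0 h, in percent of the Sub charged

- Follow time: by 120 min the epsilon run has levelled, yet its Sub, Sub.Rea and Int2 sum to 77.0%, so you credit the gap to Int, exchanging with Sub.
- Treat that exchange as fast: those readings give 58.2% as Sub over the pool of Sub plus Int, the free share, and zeta's last readings give 61.2%.
- Now draw the flask. Gamma's first 20.0 min, scaled by mean [Rea], gives a pool half-life of 15.5 min at the flask's starting [Rea] once the share holds, but 9.02 min at the very start, when Sub is the whole pool.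
- The knee comes early: epsilon's share already reads 63.8% at 8.00 min.
- Gamma's Int2 climbs steadily while its Sub.Rea falls, which reads as crystals holding dissolved Sub.Rea steady. Int2 and pool loss then both carry [Rea], which cancels: Int2 gained per unit of the logarithm of the pool's fall, a selectivity factor, is 0.144.
- The level: each Int2 costs a second Rea, so with no Rea left in your ledger, the pool equals Int2 less the excess of 10.0%. Two passes give 17.9% and 14.8%; I take the middle, 16.3%, hence Sub 9.49%, Int2 26.3% and, leaving Rea.Int2 aside, Sub.Rea 57.3%, what the pool and Int2 leave of the Sub charged.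
- The forecast, saying “Sub is therefore about 60% of the pool”, gives Sub 9%, Sub.Rea 64%, Int2 19% and Rea.Int2 1%, parting from my reckoning on Sub.Rea and Int2.
- The flask gives Sub 12.4%, Sub.Rea 51.9%, Int2 24.8% and Rea.Int2 0.956%.

    Sub + Rea → Sub.Rea (k = 0.200 /M/min)
    Rea + Sub.Rea → Int2 (k = 0.590 /M/min)
    Rea + Int2 → Rea.Int2 (k = 0.00580 /M/min)
    Tsp ⇌ Sub.Rea, rate k4*(cs4 - [Sub.Rea]) while solid is left; crystals form when [Sub.Rea] > cs4 (solubility = 13.0 mM, k = 6.30 /min)
    Sub ⇌ Int (K = 0.790, k = 0.100 /min)

- In the flask at 2.0 h, Rea uses Sub at 0.046 of the forward rate of Sub into Int, and the exchange relaxes with a half-life of 0.0510 h, short against 2.0 h. Apply the free share 58.2% to the flask's Sub plus Int and you get 13.0% against Sub 12.4%, and in the neighbour flask with 0.26 M of Rea you get 28.0% against Sub 26.8%.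

The runs come from a simulation with constants of no real substance; noise was put on by code.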